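**Plan**
1. Numbering and enabling feature: ring A is O1, C2 (CH3), C3 (C7H2–O8H), C4 (C10H2–C9(=O)O arm), C5 (CO2Me), C6. O1=C6–C5=C4 is a 2-formylacrylate 1-oxadiene and C2=C3 is the alkene of (E)-crotyl alcohol. O8 can be bonded to C9, so C3–C7–O8–C9–C10–C4 becomes a six-membered ring B.
2. Retrosynthesis: cut the O–CH2 bond of the hydroxytyrosyl ester and join O8 to C9 (δ-lactone, then crotyl acetal). Then cut O1–C2, C3–C4 and C4=C5 together, which leaves 3,3-bis(crotyloxy)propanal and methyl 3-oxopropanoate.
3. Forward: rings A and B arise together in one flask by Knoevenagel condensation followed by an intramolecular inverse-demand oxa-Diels–Alder reaction. Ring B is oxidised to the lactone and opened by hydroxide, the arene chain is joined last by carboxylate alkylation, and hydrogenolysis ends the route.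
4. Stereochemistry: C2/C3 trans comes from suprafacial addition to the (E)-alkene and C3/C4 trans from the exo chair of the tether. The absolute configuration comes from a chiral one-point Lewis acid of trivalent chromium on the formyl oxygen. The fourth centre, C9, is erased on oxidation.

Key step: step 4

Assumption: the sense of induction of [Cr(L)]SbF6 (H2L = Schiff base of 3-(1-adamantyl)-2-hydroxy-5-methylbenzaldehyde with cis-1-amino-2-indanol) on this new heterodiene cannot be predicted with certainty; the two ligand enantiomers are equally available, and the route is written for the one that a trial run shows to deliver the drawn configuration.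

Step 1
Reactants: 1 methyl 3,3-dimethoxypropanoate; 2 (E)-but-2-en-1-ol (crotyl alcohol)
Product: 3 methyl 3,3-bis[(E)-but-2-enyloxy]propanoate
Conditions: 2 (4 equiv), PPTS (5 mol %), toluene, 85 °C, MeOH distilled off as the azeotrope
Reagents that add atoms: none
Why: Acid-catalysed transacetalisation is an equilibrium driven to the bis-crotyl acetal by removing the volatile methanol, and the mild pyridinium acid keeps β-elimination to the alkoxyacrylate and ionisation of the allylic alcohol slow.

Step 2
Reactants: 3 methyl 3,3-bis[(E)-but-2-enyloxy]propanoate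
Product: 4 3,3-bis[(E)-but-2-enyloxy]propanal
Conditions: iBu2AlH (DIBAL-H, 1.05 equiv), CH2Cl2, −78 °C; aq. KNaC4H4O6 (potassium sodium tartrate); used crude at once
Reagents that add atoms: none
Why: Partial ester reduction with DIBAL-H at −78 °C stops at the aluminium hemiacetal, here held by a β-acetal oxygen, and frees the aldehyde only on work-up, as is routine for 3,3-dialkoxypropanoates.

Step 3
Reactants: 5 methyl acetate; 6 methyl formate
Product: 7 sodium (E)-3-methoxy-3-oxoprop-1-en-1-olate (sodium enolate of methyl 3-oxopropanoate)
Conditions: NaH (1.0 equiv), Et2O, 0 °C → rt; precipitate filtered and dried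
Reagents that add atoms: sodium hydride, [Na+].[H-]
Why: In this crossed Claisen condensation the non-enolisable, more electrophilic formate acylates the acetate enolate, and precipitation of the stabilised sodium enolate drives the reaction and avoids handling the self-condensing free aldehyde.

Step 4
Reactants: 4 3,3-bis[(E)-but-2-enyloxy]propanal; 7 sodium (E)-3-methoxy-3-oxoprop-1-en-1-olate
Product: 10 methyl (1R,4aS,6R,8aR)-6-[(E)-but-2-enyloxy]-1-methyl-4a,5,8,8a-tetrahydro-1H,6H-pyrano[3,4-c]pyran-4-carboxylate (trans-fused rings A/B; crotyloxy group axial at C9), via methyl 3-oxopropanoate 8 (not isolated), via formylacrylate oxadiene 9 (not isolated)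
Conditions: 7 (1.3 equiv), AcOH (1.3 equiv, slow addition), ethylenediammonium diacetate (EDDA, 5 mol %), 4 Å MS, CH2Cl2, −20 → 0 °C; cold filtration through Celite into [Cr(L)]SbF6 (10 mol %, enantiomer giving 10, prepared beforehand from CrCl(L) and AgSbF6), 4 Å MS, CH2Cl2 (0.02 M), 0 °C → rt
Reagents that add atoms: none
Why: Proposed new method: acetic acid releases 8 from 7, the amine salt condenses it with 4 (Knoevenagel condensation, C4=C5), and the electron-poor 1-oxadiene O1=C6–C5=C4 of 9, bound through its formyl oxygen to the cationic complex of trivalent chromium, adds one tethered (E)-crotyl alkene in a concerted but asynchronous inverse-electron-demand [4+2] cycloaddition in which C3–C4 runs ahead of O1–C2. The closest known reaction types are the diastereoselective domino Knoevenagel–intramolecular oxa-Diels–Alder reaction of alkylidene 1,3-dicarbonyl compounds with unactivated alkenes and the enantioselective inverse-demand hetero-Diels–Alder reaction of α,β-unsaturated aldehydes with enol ethers under this family of chromium Schiff-base complexes; what has not been shown is their union on a 2-formylacrylate with an unactivated alkene. A one-point binder is chosen on purpose, because a metal chelated by the formyl and the ester oxygen would hold O1=C6–C5=C4 s-trans, a geometry from which the ring cannot close, whereas coordination at the formyl lone pair syn to H6 lowers the LUMO and leaves the s-cis form accessible. Ring A closes as the six-membered ring of the [4+2] addition itself, and ring B closes in the same event in the fused mode as a six-membered ring, since the four tether atoms C10, C9, O8 and C7 link C4 to C3 and fold into a chair in the exo transition state. C2/C3 trans is fixed by suprafacial addition to the (E)-alkene, C3/C4 trans by the exo chair that places the tether anti to the heterodiene, C9 by the anomeric preference of the spectator crotyloxy group for the axial site, and the absolute sense by the ligand, which shields one face of the bound heterodiene and thereby also decides which of the two enantiotopic crotyl groups reacts. The step needs the formyl and not the ester oxygen to enter ring A (an ester carbonyl is by far the poorer heterodiene terminus), [4+2] addition instead of an ene reaction (favoured by the formyl heterodiene and the short chair-like tether), and survival of the β-acetal against vinylogous loss of crotyl alcohol, which the cold acetate buffer, the low amine loading and its removal before warming are meant to secure.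

Step 5
Reactants: 10 trans-fused crotyl acetal
Product: 11 methyl (1R,4aS,8aR)-6-hydroxy-1-methyl-4a,5,8,8a-tetrahydro-1H,6H-pyrano[3,4-c]pyran-4-carboxylate (lactol, anomeric mixture at C9)
Conditions: AcOH–THF–H2O (4:2:1), 45 °C
Reagents that add atoms: water, O
Why: Acid hydrolysis of a 2-alkoxytetrahydropyran under the conditions used for THP ethers proceeds through the ring B oxocarbenium ion, the O1–C6=C5–CO2Me unit is a vinylogous carbonate that resists protonation, and C2, C3 and C4 are untouched.

Step 6
Reactants: 11 lactol
Product: 12 methyl (1R,4aS,8aR)-1-methyl-6-oxo-4a,5,8,8a-tetrahydro-1H,6H-pyrano[3,4-c]pyran-4-carboxylate (trans-fused δ-lactone)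
Conditions: PhI(OAc)2 (1.2 equiv), TEMPO (10 mol %), CH2Cl2, rt
Reagents that add atoms: none
Why: The oxoammonium-mediated (TEMPO) oxidation of lactols to lactones is mild and leaves the donor–acceptor alkene alone, and it converts both anomers into one compound by erasing C9.

Step 7
Reactants: 13 hydroxytyrosol (4-(2-hydroxyethyl)benzene-1,2-diol)
Product: 14 2-[3,4-bis(benzyloxy)phenyl]ethanol
Conditions: BnBr (2.2 equiv), K2CO3 (2.5 equiv), acetone, reflux
Reagents that add atoms: benzyl bromide, BrCc1ccccc1
Why: In this Williamson ether synthesis K2CO3 deprotonates only the two phenols, so the aliphatic alcohol stays free.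

Step 8
Reactants: 14 2-[3,4-bis(benzyloxy)phenyl]ethanol
Product: 15 1,2-bis(benzyloxy)-4-(2-bromoethyl)benzene
Conditions: CBr4 (1.2 equiv), PPh3 (1.25 equiv), CH2Cl2, 0 °C
Reagents that add atoms: carbon tetrabromide, BrC(Br)(Br)Br
Why: The Appel reaction replaces the primary hydroxyl by bromide through SN2 attack on the alkoxyphosphonium ion under neutral conditions that benzyl ethers tolerate.

Step 9
Reactants: 12 trans-fused δ-lactone; 15 1,2-bis(benzyloxy)-4-(2-bromoethyl)benzene
Product: 17 methyl (2R,3R,4S)-4-(2-{2-[3,4-bis(benzyloxy)phenyl]ethoxy}-2-oxoethyl)-3-(hydroxymethyl)-2-methyl-3,4-dihydro-2H-pyran-5-carboxylate, via caesium hydroxy carboxylate 16 (not isolated)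
Conditions: CsOH·H2O (1.0 equiv), THF–H2O, 0 °C; evaporation, toluene azeotrope; 15 (1.2 equiv), Bu4NI (10 mol %), DMF, rt
Reagents that add atoms: caesium hydroxide, [OH-].[Cs+]
Why: One equivalent of hydroxide saponifies the δ-lactone far faster than the push–pull-deactivated conjugated methyl ester, and SN2 O-alkylation of the caesium carboxylate in DMF builds the ester without passing through the free hydroxy acid, which would relactonise; no stereocentre takes part.

Step 10
Reactants: 17 dibenzyl ether of the target
Product: 18 methyl (2R,3R,4S)-4-{2-[2-(3,4-dihydroxyphenyl)ethoxy]-2-oxoethyl}-3-(hydroxymethyl)-2-methyl-3,4-dihydro-2H-pyran-5-carboxylate (CNP0204147.1)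
Conditions: H2 (1 atm), Pd/C (10 wt %), EtOAc, rt, stopped after uptake of two equivalents
Reagents that add atoms: none
Why: Hydrogenolysis of aryl benzyl ethers over Pd/C runs under neutral conditions, so the δ-hydroxy ester should not lactonise, and the trisubstituted donor–acceptor alkene C5=C6 and the homobenzylic ester C–O bond are inert at one atmosphere.

**Compound list**
1 | methyl 3,3-dimethoxypropanoate | COC(=O)CC(OC)OC | starting material
2 | (E)-but-2-en-1-ol (crotyl alcohol) | C/C=C/CO | starting material
3 | methyl 3,3-bis[(E)-but-2-enyloxy]propanoate | COC(=O)CC(OC/C=C/C)OC/C=C/C | intermediate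
4 | 3,3-bis[(E)-but-2-enyloxy]propanal | O=CCC(OC/C=C/C)OC/C=C/C | intermediate
5 | methyl acetate | CC(=O)OC | starting material
6 | methyl formate | COC=O | starting material
7 | sodium (E)-3-methoxy-3-oxoprop-1-en-1-olate (enolate geometry of no consequence) | COC(=O)/C=C/[O-].[Na+] | intermediate
8 | methyl 3-oxopropanoate (not isolated) | COC(=O)CC=O | intermediate
9 | methyl (Z)-5,5-bis[(E)-but-2-enyloxy]-2-formylpent-2-enoate (formyl trans to the tether; not isolated) | COC(=O)/C(C=O)=C\CC(OC/C=C/C)OC/C=C/C | intermediate
10 | methyl (1R,4aS,6R,8aR)-6-[(E)-but-2-enyloxy]-1-methyl-4a,5,8,8a-tetrahydro-1H,6H-pyrano[3,4-c]pyran-4-carboxylate (trans-fused, axial anomer) | COC(=O)C1=CO[C@H](C)[C@@H](CO2)[C@@H]1C[C@@H]2OC/C=C/C | intermediate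
11 | methyl (1R,4aS,8aR)-6-hydroxy-1-methyl-4a,5,8,8a-tetrahydro-1H,6H-pyrano[3,4-c]pyran-4-carboxylate (anomeric mixture) | COC(=O)C1=CO[C@H](C)[C@@H](CO2)[C@@H]1CC2O | intermediate
12 | methyl (1R,4aS,8aR)-1-methyl-6-oxo-4a,5,8,8a-tetrahydro-1H,6H-pyrano[3,4-c]pyran-4-carboxylate | COC(=O)C1=CO[C@H](C)[C@@H](CO2)[C@@H]1CC2=O | intermediate
13 | hydroxytyrosol | OCCc1ccc(O)c(O)c1 | starting material
14 | 2-[3,4-bis(benzyloxy)phenyl]ethanol | OCCc1ccc(OCc2ccccc2)c(OCc2ccccc2)c1 | intermediate
15 | 1,2-bis(benzyloxy)-4-(2-bromoethyl)benzene | BrCCc1ccc(OCc2ccccc2)c(OCc2ccccc2)c1 | intermediate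
16 | caesium 2-[(2R,3R,4S)-3-(hydroxymethyl)-5-(methoxycarbonyl)-2-methyl-3,4-dihydro-2H-pyran-4-yl]acetate (not isolated) | COC(=O)C1=CO[C@H](C)[C@@H](CO)[C@@H]1CC(=O)[O-].[Cs+] | intermediate
17 | methyl (2R,3R,4S)-4-(2-{2-[3,4-bis(benzyloxy)phenyl]ethoxy}-2-oxoethyl)-3-(hydroxymethyl)-2-methyl-3,4-dihydro-2H-pyran-5-carboxylate | COC(=O)C1=CO[C@H](C)[C@@H](CO)[C@@H]1CC(=O)OCCc1ccc(OCc2ccccc2)c(OCc2ccccc2)c1 | intermediate
18 | methyl (2R,3R,4S)-4-{2-[2-(3,4-dihydroxyphenyl)ethoxy]-2-oxoethyl}-3-(hydroxymethyl)-2-methyl-3,4-dihydro-2H-pyran-5-carboxylate | COC(=O)C1=CO[C@H](C)[C@@H](CO)[C@@H]1CC(=O)OCCc1ccc(O)c(O)c1 | target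

**Step count:** 10 steps in total. The longest linear sequence is 7 steps (1, 2, 4, 5, 6, 9, 10).

**Steps most likely to fail**

Step 4.
- What may go wrong: crotyl alcohol may be lost from the condensation product by vinylogous β-elimination before ring closure. Residual amine or acetate may deactivate the chromium complex. The acceleration over the uncatalysed background may be too small, giving poor facial selectivity.
- Fallback: resolution replaces catalysis and only known chemistry is used. It sets out from 4 and 7 and comes back at 11.
- The metal-free domino Knoevenagel–oxa-Diels–Alder reaction (AcOH, EDDA, 4 Å MS, toluene, rt → 80 °C) should give the same trans-fused acetal as a racemate, that is 10 together with the mirror-image crotyl acetal F1.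
- Acid-catalysed exchange with (1R,2S,5R)-menthol (PPTS, toluene, crotyl alcohol removed under reduced pressure) converts the pair into the menthyl acetal of the wanted series F2 and the menthyl acetal of the mirror-image series F3.
- These diastereomers are separated by chromatography or crystallisation. Hydrolysis of F2 under the conditions of step 5 gives 11 and returns the menthol.

Step 9.
- What may go wrong: the salt may relactonise on drying, or the hydroxy ester may do so in the basic medium. Displacement at the phenethyl bromide may be slow and compete with elimination of HBr.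
- Fallback: O8 is protected before the ester is made. It sets out from 12 through the salt 16 and comes back at 17.
- Silylation of 16 (TBSCl, imidazole, DMF) gives the silyl ether silyl ester F4.
- K2CO3 in MeOH–H2O cleaves only the silyl ester and gives the silyl ether acid F5.
- Steglich esterification (EDC·HCl, DMAP, CH2Cl2) with alcohol 14 gives the silyl ether ester F6.
- HF·pyridine in THF at 0 °C frees O8–H and delivers 17. Step 8 is then not needed.

Step 2.
- What may go wrong: over-reduction to the alcohol, and loss of crotyl alcohol by β-elimination during work-up or on silica.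
- Fallback: a two-stage redox detour through a storable compound. It sets out from 3 and comes back at 4.
- LiAlH4 in Et2O at 0 °C reduces the ester fully to 3,3-bis[(E)-but-2-enyloxy]propan-1-ol F7, which can be purified.
- Buffered oxidation (Dess–Martin periodinane, NaHCO3, CH2Cl2, 0 °C) gives 4, which is filtered and used directly in step 4.

**Further compounds**
F1 | step 4 | methyl (1S,4aR,6S,8aS)-6-[(E)-but-2-enyloxy]-1-methyl-4a,5,8,8a-tetrahydro-1H,6H-pyrano[3,4-c]pyran-4-carboxylate (enantiomer of 10, formed with 10 as the racemate) | COC(=O)C1=CO[C@@H](C)[C@H](CO2)[C@H]1C[C@H]2OC/C=C/C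
F2 | step 4 | methyl (1R,4aS,6S,8aR)-1-methyl-6-{[(1R,2S,5R)-2-isopropyl-5-methylcyclohexyl]oxy}-4a,5,8,8a-tetrahydro-1H,6H-pyrano[3,4-c]pyran-4-carboxylate (axial menthyl acetal, wanted series) | COC(=O)C1=CO[C@H](C)[C@@H](CO2)[C@@H]1C[C@@H]2O[C@@H]3C[C@H](C)CC[C@H]3C(C)C
F3 | step 4 | methyl (1S,4aR,6R,8aS)-1-methyl-6-{[(1R,2S,5R)-2-isopropyl-5-methylcyclohexyl]oxy}-4a,5,8,8a-tetrahydro-1H,6H-pyrano[3,4-c]pyran-4-carboxylate (axial menthyl acetal, mirror-image core) | COC(=O)C1=CO[C@@H](C)[C@H](CO2)[C@H]1C[C@H]2O[C@@H]3C[C@H](C)CC[C@H]3C(C)C
F4 | step 9 | tert-butyldimethylsilyl 2-[(2R,3R,4S)-3-{[(tert-butyldimethylsilyl)oxy]methyl}-5-(methoxycarbonyl)-2-methyl-3,4-dihydro-2H-pyran-4-yl]acetate | COC(=O)C1=CO[C@H](C)[C@@H](CO[Si](C)(C)C(C)(C)C)[C@@H]1CC(=O)O[Si](C)(C)C(C)(C)C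
F5 | step 9 | 2-[(2R,3R,4S)-3-{[(tert-butyldimethylsilyl)oxy]methyl}-5-(methoxycarbonyl)-2-methyl-3,4-dihydro-2H-pyran-4-yl]acetic acid | COC(=O)C1=CO[C@H](C)[C@@H](CO[Si](C)(C)C(C)(C)C)[C@@H]1CC(=O)O
F6 | step 9 | methyl (2R,3R,4S)-4-(2-{2-[3,4-bis(benzyloxy)phenyl]ethoxy}-2-oxoethyl)-3-{[(tert-butyldimethylsilyl)oxy]methyl}-2-methyl-3,4-dihydro-2H-pyran-5-carboxylate | COC(=O)C1=CO[C@H](C)[C@@H](CO[Si](C)(C)C(C)(C)C)[C@@H]1CC(=O)OCCc1ccc(OCc2ccccc2)c(OCc2ccccc2)c1
F7 | step 2 | 3,3-bis[(E)-but-2-enyloxy]propan-1-ol | OCCC(OC/C=C/C)OC/C=C/C
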